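The earlier runs and the new flask are simulated for substances that don't exist; noise was put on by code.

Two flasks, two final amounts and one choice between them are asked.

common to all: substrate 0.40 M; free catalyst 10 mM

|  | partner | temperature | remark | time |
|---|---|---|---|---|
| Tuesday's | 0.11 M | 45 °C | run made earlier |  |
| Sunday's | 0.44 M | 60 °C | run made earlier |  |
| violet | 0.0800 M | 50 °C |  | 2.0 h |
| teal | 0.280 M | 70 °C |  | 2.0 h |

Tuesday's run (percent of the substrate charged)

| time / h | target / % | substrate / % |
|---|---|---|
| 0.500 | 3.2 | 96.3 |
| 1.00 | 6.5 | 92.8 |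
| 2.50 | 14.6 | 84.2 |
| 3.00 | 16.4 | 82.2 |
| 5.00 | 21.1 | 75.6 |

Sunday's run (percent of the substrate charged)

| time / min | target / % | substrate / % |
|---|---|---|
| 10.0 | 7.0 | 93.0 |
| 20.0 | 13.0 | 86.6 |
| 40.0 | 24.4 | 73.0 |
| 60.0 | 33.9 | 59.6 |
| 120 | 53.3 | 26.6 |

(readings scatter by 0.3 percentage points)



* the flask that ends with the higher amount of target, in percent of the substrate charged, or "neither" when 2 percentage points or less lies between them (violet / teal / neither)
* final target, as a percentage of the substrate charged, in violet
* final target, as a percentage of the substrate charged, in teal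

Both flasks hold less partner than substrate, so partner is taken as the limiting reagent, one partner per substrate. The partner ceiling, partner charged over substrate charged, is 20.0% in violet and 70.0% in teal; it caps target together with whatever target becomes.

Turn the question round. For teal not to win, it must lose enough target to end within 2 percentage points of violet or below it, from a ceiling 3.50 times violet's. So the loss of target has to be reckoned.

Substrate lost, held against partner charged, gives the share of partner used: 88.7% at Tuesday's last reading, 66.7% at Sunday's. Treating partner as pseudo-first-order, k = ln(charged/left)/t gives 0.437 h⁻¹ and 0.550 h⁻¹. The loss constant l is the final gap in the balance over the area under the target curve: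

Tuesday's, 45 °C: l = 0.0513 h⁻¹

Sunday's, 60 °C: l = 0.325 h⁻¹

The two runs differ in partner as well as temperature, but this estimate puts the whole difference down to temperature: carrying each constant by a steady factor per degree, violet gets k = 0.472 h⁻¹ and l = 0.0950 h⁻¹, while teal gets k = 0.642 h⁻¹ and l = 1.11 h⁻¹. On these estimates teal's loss constant is larger than its partner constant. Integrating the two steps in a row:

target = ceiling · k/(k − l) · (e^(−l t) − e^(−k t))

violet: 11.0%

teal: 16.1%

Teal leads by 5.1 points, so this reckoning answers teal.

The forecast also says teal, but with 9.3% in violet and 26% in teal, “uncertain because of the extrapolated loss”.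

The simulation gives teal: 12.6% in violet, 18.4% in teal.

    substrate + catalyst intermediate B ⇌ catalyst intermediate C (K = 34.0 L mol⁻¹, k = 1.50 L mol⁻¹ s⁻¹, Ea = 43.0 kJ mol⁻¹, ΔH = −7.00 kJ mol⁻¹)
    target → over-reaction product (k = 2.80 × 10⁻⁴ s⁻¹, Ea = 108 kJ mol⁻¹)
    catalyst intermediate C → free catalyst + target (k = 0.890 s⁻¹, Ea = 83.0 kJ mol⁻¹)
    partner + free catalyst ⇌ catalyst intermediate A (K = 30.0 L mol⁻¹, k = 0.110 L mol⁻¹ s⁻¹, Ea = 60.0 kJ mol⁻¹, ΔH = −44.0 kJ mol⁻¹)
    substrate + catalyst intermediate C → spent catalyst (k = 0.00170 L mol⁻¹ s⁻¹, Ea = 58.0 kJ mol⁻¹)
    catalyst intermediate A → by-product + catalyst intermediate B (k = 0.0150 s⁻¹, Ea = 81.0 kJ mol⁻¹)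
    (constants at 70 °C)

Violet's ceiling of 20.0%, with 28% of its partner unbound at 2.00 h, gives 14.4% of the substrate charged as partner taken up, and violet has lost 14.0% of its substrate. A neighbour of violet charged with 0.16 M of substrate has a ceiling of 50.0%. Its unbound partner stands at 28%, level with violet, so the same product is 36.0%. That neighbour has lost 34.9% of its substrate and ends with 31.4% target and 3.48% over-reaction product.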